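**Plan**
1. Retrosynthesis: the C8'–C9' single bond of the dodecaene is cut last (C16 trienyl iodide + C34 polyenyne). Further cuts are C11=C12 (Wittig), C11'=C12' (Horner–Wadsworth–Emmons) and C6–C7 (Stille) on the ring side, and C7'=C8' (Takai) and C3'=C4' (Horner–Wadsworth–Emmons) on the open-chain side.
2. Enabling feature: C9' carries only a methyl group and sits between C8'–H and C10'–H, so C9'=C10' can be stored as a methyl-capped alkyne C9'≡C10'. Cp2Zr(H)Cl adds syn across it, zirconium settles on the less hindered C9' by equilibration, and this C9' organometallic is coupled with the C8' iodide in the same flask.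
3. Forward, ring side: the cyclopentene of (R)-campholenic aldehyde is opened and reclosed (ozonolysis, aldol) to the six-membered ring C1–C6, then methylated, triflated and extended to a C20 Wittig salt, which is joined to a C14 enynal made from the C10 dialdehyde.
4. Forward, open-chain side: (R)-lavandulol is hydrated at its isopropenyl group and extended to the C16 (E,E,E)-trienyl iodide; the halves are joined at C8'–C9' and both silyl ethers are removed.
5. Stereochemistry: C2 (R) comes unchanged from campholenic aldehyde and C2' (S) from (R)-lavandulol. Alkene geometry comes from stabilised ylides and phosphonates, syn hydrometalation, Takai olefination and an iodine equilibration of C11=C12.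

Key step: step 22

Assumption: (R)-lavandulol and (R)-campholenic aldehyde (the ZnBr2 rearrangement product of (−)-α-pinene oxide) are bought as single enantiomers; neither stereocentre is enolisable at any stage of the route.

**Step 1**
Reactants: 1 (R)-campholenic aldehyde
Product: 2 ethyl (2E)-2-methyl-4-[(1R)-2,2,3-trimethylcyclopent-3-en-1-yl]but-2-enoate
Conditions: Ph3P=C(Me)CO2Et (1.2 equiv), CH2Cl2, rt
Reagents that add atoms: ethyl 2-(triphenylphosphoranylidene)propanoate, CCOC(=O)C(C)=P(c1ccccc1)(c1ccccc1)c1ccccc1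
Why: Wittig olefination with the stabilised ylide should give the (E)-enoate; the stereocentre is β to the carbonyl and cannot epimerise.

**Step 2**
Reactants: 2 ethyl (2E)-2-methyl-4-[(1R)-2,2,3-trimethylcyclopent-3-en-1-yl]but-2-enoate
Product: 3 ethyl (2E,5S)-2,6,6-trimethyl-7-oxo-5-(2-oxoethyl)oct-2-enoate
Conditions: O3, CH2Cl2, −78 °C (Sudan Red 7B end point); then Me2S, −78 °C → rt
Reagents that add atoms: ozone, [O-][O+]=O
Why: Ozonolysis with reductive work-up; the strained, electron-rich ring alkene should react far faster than the electron-poor conjugated enoate, so only the ring is opened to the 1,5-keto aldehyde.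

**Step 3**
Reactants: 3 ethyl (2E,5S)-2,6,6-trimethyl-7-oxo-5-(2-oxoethyl)oct-2-enoate
Product: 4 ethyl (2E)-4-[(1R)-2,2-dimethyl-3-oxocyclohex-4-en-1-yl]-2-methylbut-2-enoate
Conditions: piperidine (0.2 equiv), AcOH (0.2 equiv), toluene, 80 °C
Reagents that add atoms: none
Why: Intramolecular aldol condensation; only the ketone methyl group can reach the aldehyde through a six-membered ring (the other α-carbon is quaternary), so the former five-membered ring is expanded to the cyclohexenone.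

**Step 4**
Reactants: 4 ethyl (2E)-4-[(1R)-2,2-dimethyl-3-oxocyclohex-4-en-1-yl]-2-methylbut-2-enoate
Product: 6 ethyl (2E)-2-methyl-4-[(1R)-2,2,4-trimethyl-3-oxocyclohexyl]but-2-enoate (C4 epimers), via potassium enolate 5 (not isolated)
Conditions: K[BH(s-Bu)3] (1.05 equiv), THF, −78 °C; then MeI (5 equiv), −78 → 0 °C
Reagents that add atoms: iodomethane, CI
Why: Conjugate reduction of the β-unsubstituted enone gives the enolate regiospecifically and its C-methylation (reductive alkylation) installs the C5 methyl group; this carbon becomes sp2 in step 5, so its configuration does not matter.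

**Step 5**
Reactants: 6 ethyl (2E)-2-methyl-4-[(1R)-2,2,4-trimethyl-3-oxocyclohexyl]but-2-enoate
Product: 8 ethyl (2E)-2-methyl-4-[(1R)-2,2,4-trimethyl-3-(trifluoromethylsulfonyloxy)cyclohex-3-en-1-yl]but-2-enoate, via potassium enolate 7 (not isolated)
Conditions: KN(SiMe3)2 (1.1 equiv), THF, −78 °C; then PhNTf2, −78 → 0 °C
Reagents that add atoms: N-phenylbis(trifluoromethanesulfonimide), O=S(=O)(N(c1ccccc1)S(=O)(=O)C(F)(F)F)C(F)(F)F
Why: Enol triflate formation; the ketone has a single enolisable hydrogen, which should be more acidic than the γ-CH2 of the α-methyl enoate, so only the tetrasubstituted C5=C6 triflate can form.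

**Step 6**
Reactants: 8 ethyl (2E)-2-methyl-4-[(1R)-2,2,4-trimethyl-3-(trifluoromethylsulfonyloxy)cyclohex-3-en-1-yl]but-2-enoate
Product: 9 (5R)-5-[(2E)-4-hydroxy-3-methylbut-2-en-1-yl]-2,6,6-trimethylcyclohex-1-en-1-yl trifluoromethanesulfonate
Conditions: i-Bu2AlH (2.5 equiv), CH2Cl2, −78 °C; aq. potassium sodium tartrate
Reagents that add atoms: none
Why: 1,2-Reduction of the conjugated ester to the (E)-allylic alcohol; the vinyl triflate is inert to the hydride at low temperature.

**Step 7**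
Reactants: 9 (5R)-5-[(2E)-4-hydroxy-3-methylbut-2-en-1-yl]-2,6,6-trimethylcyclohex-1-en-1-yl trifluoromethanesulfonate
Product: 10 (5R)-5-[(2E)-4-(tert-butyldiphenylsilyloxy)-3-methylbut-2-en-1-yl]-2,6,6-trimethylcyclohex-1-en-1-yl trifluoromethanesulfonate
Conditions: t-BuPh2SiCl, imidazole, CH2Cl2, rt
Reagents that add atoms: tert-butyl(chloro)diphenylsilane, CC(C)(C)[Si](Cl)(c1ccccc1)c1ccccc1
Why: Silylation of the primary alcohol; this bulky silyl ether should survive the acidic phosphonium salt formation and the organometallic steps.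

**Step 8**
Reactants: 11 (2E)-3-methylpent-2-en-4-yn-1-ol
Product: 12 (2E,4E)-3-methyl-5-(tributylstannyl)penta-2,4-dien-1-ol
Conditions: Bu3SnH (1.1 equiv), PdCl2(PPh3)2 (2 mol %), THF, 0 °C
Reagents that add atoms: tributylstannane, CCCC[SnH](CCCC)CCCC
Why: Pd-catalysed syn hydrostannation of the terminal alkyne should place tin on the terminal carbon and set the 4E geometry.

**Step 9**
Reactants: 10 (5R)-5-[(2E)-4-(tert-butyldiphenylsilyloxy)-3-methylbut-2-en-1-yl]-2,6,6-trimethylcyclohex-1-en-1-yl trifluoromethanesulfonate; 12 (2E,4E)-3-methyl-5-(tributylstannyl)penta-2,4-dien-1-ol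
Product: 13 (2E,4E)-5-{(5R)-5-[(2E)-4-(tert-butyldiphenylsilyloxy)-3-methylbut-2-en-1-yl]-2,6,6-trimethylcyclohex-1-en-1-yl}-3-methylpenta-2,4-dien-1-ol
Conditions: Pd2(dba)3 (3 mol %), AsPh3 (24 mol %), LiCl (3 equiv), NMP, 50 °C, dark
Reagents that add atoms: none
Why: Stille coupling of the hindered tetrasubstituted enol triflate with the dienylstannane forms C6–C7 with retention of both alkene geometries, as is known for the parent 2,6,6-trimethylcyclohexenyl triflate.

**Step 10**
Reactants: 13 (2E,4E)-5-{(5R)-5-[(2E)-4-(tert-butyldiphenylsilyloxy)-3-methylbut-2-en-1-yl]-2,6,6-trimethylcyclohex-1-en-1-yl}-3-methylpenta-2,4-dien-1-ol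
Product: 14 [(2E,4E)-5-{(5R)-5-[(2E)-4-(tert-butyldiphenylsilyloxy)-3-methylbut-2-en-1-yl]-2,6,6-trimethylcyclohex-1-en-1-yl}-3-methylpenta-2,4-dien-1-yl]triphenylphosphonium bromide
Conditions: PPh3·HBr (1.1 equiv), MeOH/CH2Cl2, 0 °C → rt
Reagents that add atoms: triphenylphosphine hydrobromide, Br.c1ccc(cc1)P(c1ccccc1)c1ccccc1
Why: Acid-mediated ionisation of the dienylic alcohol to a pentadienyl cation and capture by PPh3, the standard entry to carotenoid Wittig salts; the isolated allylic silyl ether should not ionise.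

**Step 11**
Reactants: 15 1-bromobut-2-yne
Product: 16 diethyl but-2-yn-1-ylphosphonate
Conditions: P(OEt)3 (1.2 equiv), neat, 130 °C
Reagents that add atoms: triethyl phosphite, CCOP(OCC)OCC
Why: Michaelis–Arbuzov reaction of the primary propargylic bromide.

**Step 12**
Reactants: 17 (2E,4E,6E)-2,7-dimethylocta-2,4,6-trienedial; 16 diethyl but-2-yn-1-ylphosphonate
Product: 19 (2E,4E,6E,8E)-2,7-dimethyldodeca-2,4,6,8-tetraen-10-ynal, via sodium phosphonate anion 18 (not isolated)
Conditions: 16, NaN(SiMe3)2 (1.0 equiv), THF, −78 °C; added slowly to 17 (3 equiv), THF, −78 → 0 °C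
Reagents that add atoms: none
Why: Horner–Wadsworth–Emmons olefination should give the (E)-enyne; excess dialdehyde and inverse addition keep the reaction to one aldehyde group.

**Step 13**
Reactants: 14 the C20 phosphonium bromide; 19 (2E,4E,6E,8E)-2,7-dimethyldodeca-2,4,6,8-tetraen-10-ynal
Product: 22 tert-butyl{[(2E)-2-methyl-4-{(1R)-2,2,4-trimethyl-3-[(1E,3E,5E,7E,9E,11E,13E)-3,7,12-trimethylheptadeca-1,3,5,7,9,11,13-heptaen-15-yn-1-yl]cyclohex-3-en-1-yl}but-2-en-1-yl]oxy}diphenylsilane, via phosphorus ylide 20 (not isolated), via 11Z polyenyne 21 (not isolated)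
Conditions: 14, NaN(SiMe3)2 (1.05 equiv), THF, −78 °C; 19, −78 → 0 °C; then I2 (1 mol %), CH2Cl2/hexane, rt, daylight
Reagents that add atoms: none
Why: Wittig olefination forms C11=C12 as an E/Z mixture, and the iodine-catalysed equilibration should funnel the hindered 11Z isomer (C13 methyl against C10–H) into the all-E polyenyne.

**Step 14**
Reactants: 23 (R)-lavandulol
Product: 24 (2R)-5-methyl-2-(prop-1-en-2-yl)hex-4-en-1-yl acetate
Conditions: Ac2O, pyridine, DMAP (cat.), CH2Cl2, rt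
Reagents that add atoms: acetic anhydride, CC(=O)OC(C)=O
Why: Acetylation masks the primary hydroxyl so that it cannot add to a mercurinium ion in step 15.

**Step 15**
Reactants: 24 (2R)-5-methyl-2-(prop-1-en-2-yl)hex-4-en-1-yl acetate
Product: 27 (2S)-3-methyl-2-(3-methylbut-2-en-1-yl)butane-1,3-diol, via organomercurial 25 (not isolated), via hydroxy acetate 26 (not isolated)
Conditions: Hg(OAc)2 (1.0 equiv), THF/H2O 1:1, 0 °C → rt; then 3 M NaOH, NaBH4, 0 °C; then K2CO3, MeOH, rt
Reagents that add atoms: water, O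
Why: Markovnikov oxymercuration should be much faster at the 1,1-disubstituted isopropenyl group than at the trisubstituted prenyl alkene; reductive demercuration and methanolysis give the diol, with the stereocentre untouched (R becomes S only by priority).

**Step 16**
Reactants: 27 (2S)-3-methyl-2-(3-methylbut-2-en-1-yl)butane-1,3-diol
Product: 28 (2S)-3-methyl-2-(3-methylbut-2-en-1-yl)-1,3-bis(triethylsilyloxy)butane
Conditions: Et3SiOTf (2.5 equiv), 2,6-lutidine, CH2Cl2, −78 → 0 °C
Reagents that add atoms: triethylsilyl trifluoromethanesulfonate, CC[Si](CC)(CC)OS(=O)(=O)C(F)(F)F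
Why: Silylation of both hydroxyls; the silyl triflate is needed for the tertiary one.

**Step 17**
Reactants: 28 (2S)-3-methyl-2-(3-methylbut-2-en-1-yl)-1,3-bis(triethylsilyloxy)butane
Product: 29 (2R)-5-methyl-2-[2-(triethylsilyloxy)propan-2-yl]hex-4-enal
Conditions: (COCl)2 (4 equiv), DMSO (8 equiv), CH2Cl2, −78 → −30 °C; then Et3N, −78 → 0 °C
Reagents that add atoms: none
Why: Under Swern conditions the primary triethylsilyl ether is cleaved by the chlorosulfonium salt and oxidised in the same pot while the tertiary silyl ether stays; the cold amine work-up guards the α-stereocentre.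

**Step 18**
Reactants: 29 (2R)-5-methyl-2-[2-(triethylsilyloxy)propan-2-yl]hex-4-enal
Product: 30 ethyl (2E,4E,6S)-3,7-dimethyl-6-(3-methylbut-2-en-1-yl)-7-(triethylsilyloxy)octa-2,4-dienoate
Conditions: (EtO)2P(O)CH2C(Me)=CHCO2Et, LiN(SiMe3)2, THF/DMPU, −78 → 0 °C; 2Z isomer removed by chromatography
Reagents that add atoms: triethyl (2E)-3-methyl-4-phosphonobut-2-enoate, CCOC(=O)/C=C(\C)CP(=O)(OCC)OCC
Why: Vinylogous Horner–Wadsworth–Emmons olefination should form C3'=C4' with E geometry; addition to the aldehyde at low temperature should outrun enolisation of the α-stereocentre.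

**Step 19**
Reactants: 30 ethyl (2E,4E,6S)-3,7-dimethyl-6-(3-methylbut-2-en-1-yl)-7-(triethylsilyloxy)octa-2,4-dienoate
Product: 31 (2E,4E,6S)-3,7-dimethyl-6-(3-methylbut-2-en-1-yl)-7-(triethylsilyloxy)octa-2,4-dien-1-ol
Conditions: i-Bu2AlH (2.2 equiv), CH2Cl2, −78 °C; aq. potassium sodium tartrate
Reagents that add atoms: none
Why: 1,2-Reduction of the dienoate to the dienol without touching the silyl ether or the alkenes.

**Step 20**
Reactants: 31 (2E,4E,6S)-3,7-dimethyl-6-(3-methylbut-2-en-1-yl)-7-(triethylsilyloxy)octa-2,4-dien-1-ol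
Product: 32 (2E,4E,6S)-3,7-dimethyl-6-(3-methylbut-2-en-1-yl)-7-(triethylsilyloxy)octa-2,4-dienal
Conditions: MnO2 (20 equiv), CH2Cl2, rt
Reagents that add atoms: none
Why: Selective oxidation of the allylic alcohol to the dienal by MnO2.

**Step 21**
Reactants: 32 (2E,4E,6S)-3,7-dimethyl-6-(3-methylbut-2-en-1-yl)-7-(triethylsilyloxy)octa-2,4-dienal
Product: 33 triethyl{[(3S,4E,6E,8E)-9-iodo-2,6-dimethyl-3-(3-methylbut-2-en-1-yl)nona-4,6,8-trien-2-yl]oxy}silane
Conditions: CrCl2 (6 equiv), CHI3 (2 equiv), 1,4-dioxane/THF 6:1, 0 °C → rt, dark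
Reagents that add atoms: iodoform, IC(I)I
Why: Takai olefination; the geminal dichromium carbenoid from iodoform adds to the aldehyde and eliminates to the (E)-vinyl iodide (C7'=C8').

**Step 22**
Reactants: 22 the C34 polyenyne; 33 the C16 trienyl iodide
Product: 36 bis-silyl ether of the target (1'-O-triethylsilyl; tert-butyldiphenylsilyl on the side-chain oxygen; all-E), via alkenylzirconocene 34 (not isolated), via alkenylzinc chloride 35 (not isolated)
Conditions: 22 (1.1 equiv), Cp2Zr(H)Cl (1.25 equiv), THF, rt → 40 °C, dark; ZnCl2 (1.3 equiv), THF, 0 °C; then 33 (1.0 equiv), Pd(PPh3)4 (5 mol %), rt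
Reagents that add atoms: none
Why: Zr–H adds syn across C9'≡C10', and the regioisomeric alkenylzirconocenes interconvert through reversible second Zr–H addition and β-hydride elimination, so the mixture should drain into the isomer with zirconium on the methyl-bearing, less hindered and linearly conjugated C9'. Transmetalation to zinc gives 35, which enters a Negishi cycle: zerovalent palladium inserts into the C8'–I bond of 33, transmetalation and reductive elimination then form C8'–C9' with retention at both alkenes. The closest known reaction type is the one-pot hydrozirconation of 2-alkynes under thermodynamic regiocontrol followed by Pd/ZnCl2-mediated coupling with alkenyl iodides to trisubstituted dienes. No ring is closed and no stereocentre is formed; the step sets the 9'E geometry (H on C10' cis to the metal, so the methyl is cis to C11') and carries the 7'E geometry over from 33. It needs chemoselectivity for the one C≡C over nine C=C and regioselectivity for C9' over C10'; the first rests on the much higher rate of alkyne hydrozirconation and the second on the methyl cap being the smallest substituent on the alkyne. Both hydroxyls are silylated so that neither can protonate the organometallics.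

**Step 23**
Reactants: 36 bis-silyl ether of the target
Product: 37 (2R,2'S)-2-[(2E)-4-hydroxy-3-methylbut-2-en-1-yl]-2'-(3-methylbut-2-en-1-yl)-3',4'-didehydro-1',2'-dihydro-β,ψ-caroten-1'-ol (CNP0286110.1)
Conditions: Bu4NF (6 equiv), THF, 0 °C → rt, dark, argon
Reagents that add atoms: none
Why: Fluoride-mediated cleavage of both silyl ethers; the polyene and both stereocentres are inert to fluoride.

**Compound list**
1 | (R)-campholenic aldehyde, 2-[(1R)-2,2,3-trimethylcyclopent-3-en-1-yl]acetaldehyde | CC1=CC[C@H](CC=O)C1(C)C | starting material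
2 | ethyl (2E)-2-methyl-4-[(1R)-2,2,3-trimethylcyclopent-3-en-1-yl]but-2-enoate | CC1=CC[C@H](C/C=C(\C)C(=O)OCC)C1(C)C | intermediate
3 | ethyl (2E,5S)-2,6,6-trimethyl-7-oxo-5-(2-oxoethyl)oct-2-enoate | O=CC[C@H](C/C=C(\C)C(=O)OCC)C(C)(C)C(C)=O | intermediate
4 | ethyl (2E)-4-[(1R)-2,2-dimethyl-3-oxocyclohex-4-en-1-yl]-2-methylbut-2-enoate | O=C1C=CC[C@H](C/C=C(\C)C(=O)OCC)C1(C)C | intermediate
5 | potassium (5R)-5-[(2E)-4-ethoxy-3-methyl-4-oxobut-2-en-1-yl]-6,6-dimethylcyclohex-1-en-1-olate (not isolated) | [K+].[O-]C1=CCC[C@H](C/C=C(\C)C(=O)OCC)C1(C)C | intermediate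
6 | ethyl (2E)-2-methyl-4-[(1R)-2,2,4-trimethyl-3-oxocyclohexyl]but-2-enoate (C4 epimers) | O=C1C(C)CC[C@H](C/C=C(\C)C(=O)OCC)C1(C)C | intermediate
7 | potassium (5R)-5-[(2E)-4-ethoxy-3-methyl-4-oxobut-2-en-1-yl]-2,6,6-trimethylcyclohex-1-en-1-olate (not isolated) | [K+].[O-]C1=C(C)CC[C@H](C/C=C(\C)C(=O)OCC)C1(C)C | intermediate
8 | ethyl (2E)-2-methyl-4-[(1R)-2,2,4-trimethyl-3-(trifluoromethylsulfonyloxy)cyclohex-3-en-1-yl]but-2-enoate | O=S(=O)(OC1=C(C)CC[C@H](C/C=C(\C)C(=O)OCC)C1(C)C)C(F)(F)F | intermediate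
9 | (5R)-5-[(2E)-4-hydroxy-3-methylbut-2-en-1-yl]-2,6,6-trimethylcyclohex-1-en-1-yl trifluoromethanesulfonate | O=S(=O)(OC1=C(C)CC[C@H](C/C=C(\C)CO)C1(C)C)C(F)(F)F | intermediate
10 | (5R)-5-[(2E)-4-(tert-butyldiphenylsilyloxy)-3-methylbut-2-en-1-yl]-2,6,6-trimethylcyclohex-1-en-1-yl trifluoromethanesulfonate | O=S(=O)(OC1=C(C)CC[C@H](C/C=C(\C)CO[Si](c2ccccc2)(c2ccccc2)C(C)(C)C)C1(C)C)C(F)(F)F | intermediate
11 | (2E)-3-methylpent-2-en-4-yn-1-ol | C#C/C(C)=C/CO | starting material
12 | (2E,4E)-3-methyl-5-(tributylstannyl)penta-2,4-dien-1-ol | CCCC[Sn](CCCC)(CCCC)/C=C/C(C)=C/CO | intermediate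
13 | (2E,4E)-5-{(5R)-5-[(2E)-4-(tert-butyldiphenylsilyloxy)-3-methylbut-2-en-1-yl]-2,6,6-trimethylcyclohex-1-en-1-yl}-3-methylpenta-2,4-dien-1-ol | OC/C=C(C)/C=C/C1=C(C)CC[C@H](C/C=C(\C)CO[Si](c2ccccc2)(c2ccccc2)C(C)(C)C)C1(C)C | intermediate
14 | [(2E,4E)-5-{(5R)-5-[(2E)-4-(tert-butyldiphenylsilyloxy)-3-methylbut-2-en-1-yl]-2,6,6-trimethylcyclohex-1-en-1-yl}-3-methylpenta-2,4-dien-1-yl]triphenylphosphonium bromide | [Br-].c1ccccc1[P+](c1ccccc1)(c1ccccc1)C/C=C(C)/C=C/C1=C(C)CC[C@H](C/C=C(\C)CO[Si](c2ccccc2)(c2ccccc2)C(C)(C)C)C1(C)C | intermediate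
15 | 1-bromobut-2-yne | CC#CCBr | starting material
16 | diethyl but-2-yn-1-ylphosphonate | CC#CCP(=O)(OCC)OCC | intermediate
17 | (2E,4E,6E)-2,7-dimethylocta-2,4,6-trienedial | O=C/C(C)=C/C=C/C=C(C)/C=O | starting material
18 | sodium 1-(diethoxyphosphoryl)but-2-yn-1-ide (not isolated) | [Na+].CC#C[CH-]P(=O)(OCC)OCC | intermediate
19 | (2E,4E,6E,8E)-2,7-dimethyldodeca-2,4,6,8-tetraen-10-ynal | CC#C/C=C/C(C)=C/C=C/C=C(C)/C=O | intermediate
20 | ylide of 14, [(2E,4E)-5-{ring as in 13}-3-methylpenta-2,4-dien-1-ylidene]triphenylphosphorane (not isolated) | c1ccccc1P(c1ccccc1)(c1ccccc1)=C/C=C(C)/C=C/C1=C(C)CC[C@H](C/C=C(\C)CO[Si](c2ccccc2)(c2ccccc2)C(C)(C)C)C1(C)C | intermediate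
21 | 11Z isomer of 22 (heptadeca-1E,3E,5Z,7E,9E,11E,13E-heptaen-15-ynyl chain; not isolated) | CC#C/C=C/C(C)=C/C=C/C=C(C)/C=C\C=C(C)\C=C\C1=C(C)CC[C@H](C/C=C(\C)CO[Si](c2ccccc2)(c2ccccc2)C(C)(C)C)C1(C)C | intermediate
22 | tert-butyl{[(2E)-2-methyl-4-{(1R)-2,2,4-trimethyl-3-[(1E,3E,5E,7E,9E,11E,13E)-3,7,12-trimethylheptadeca-1,3,5,7,9,11,13-heptaen-15-yn-1-yl]cyclohex-3-en-1-yl}but-2-en-1-yl]oxy}diphenylsilane (C34 polyenyne) | CC#C/C=C/C(C)=C/C=C/C=C(C)/C=C/C=C(C)/C=C/C1=C(C)CC[C@H](C/C=C(\C)CO[Si](c2ccccc2)(c2ccccc2)C(C)(C)C)C1(C)C | intermediate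
23 | (R)-lavandulol, (2R)-5-methyl-2-(prop-1-en-2-yl)hex-4-en-1-ol | CC(C)=CC[C@@H](CO)C(C)=C | starting material
24 | (2R)-5-methyl-2-(prop-1-en-2-yl)hex-4-en-1-yl acetate | CC(C)=CC[C@@H](COC(C)=O)C(C)=C | intermediate
25 | acetoxy[(3S)-3-(acetoxymethyl)-2-hydroxy-2,6-dimethylhept-5-en-1-yl]mercury (C2 epimers; not isolated) | CC(C)=CC[C@@H](COC(C)=O)C(C)(O)C[Hg]OC(C)=O | intermediate
26 | (2S)-3-hydroxy-3-methyl-2-(3-methylbut-2-en-1-yl)butyl acetate (not isolated) | CC(C)=CC[C@@H](COC(C)=O)C(C)(C)O | intermediate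
27 | (2S)-3-methyl-2-(3-methylbut-2-en-1-yl)butane-1,3-diol | CC(C)=CC[C@@H](CO)C(C)(C)O | intermediate
28 | (2S)-3-methyl-2-(3-methylbut-2-en-1-yl)-1,3-bis(triethylsilyloxy)butane | CC(C)=CC[C@@H](CO[Si](CC)(CC)CC)C(C)(C)O[Si](CC)(CC)CC | intermediate
29 | (2R)-5-methyl-2-[2-(triethylsilyloxy)propan-2-yl]hex-4-enal | CC(C)=CC[C@@H](C=O)C(C)(C)O[Si](CC)(CC)CC | intermediate
30 | ethyl (2E,4E,6S)-3,7-dimethyl-6-(3-methylbut-2-en-1-yl)-7-(triethylsilyloxy)octa-2,4-dienoate | CC(C)=CC[C@@H](/C=C/C(C)=C/C(=O)OCC)C(C)(C)O[Si](CC)(CC)CC | intermediate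
31 | (2E,4E,6S)-3,7-dimethyl-6-(3-methylbut-2-en-1-yl)-7-(triethylsilyloxy)octa-2,4-dien-1-ol | CC(C)=CC[C@@H](/C=C/C(C)=C/CO)C(C)(C)O[Si](CC)(CC)CC | intermediate
32 | (2E,4E,6S)-3,7-dimethyl-6-(3-methylbut-2-en-1-yl)-7-(triethylsilyloxy)octa-2,4-dienal | CC(C)=CC[C@@H](/C=C/C(C)=C/C=O)C(C)(C)O[Si](CC)(CC)CC | intermediate
33 | triethyl{[(3S,4E,6E,8E)-9-iodo-2,6-dimethyl-3-(3-methylbut-2-en-1-yl)nona-4,6,8-trien-2-yl]oxy}silane (C16 trienyl iodide) | CC(C)=CC[C@@H](/C=C/C(C)=C/C=C/I)C(C)(C)O[Si](CC)(CC)CC | intermediate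
34 | (E)-alkenylzirconocene chloride from 22: Cp2Zr(Cl) on C9', H on C10' cis to Zr (not isolated) | Cl[Zr](C1C=CC=C1)(C1C=CC=C1)/C(C)=C/C=C/C(C)=C/C=C/C=C(C)/C=C/C=C(C)/C=C/C1=C(C)CC[C@H](C/C=C(\C)CO[Si](c2ccccc2)(c2ccccc2)C(C)(C)C)C1(C)C | intermediate
35 | (E)-alkenylzinc chloride from 34: ZnCl on C9' (not isolated) | Cl[Zn]/C(C)=C/C=C/C(C)=C/C=C/C=C(C)/C=C/C=C(C)/C=C/C1=C(C)CC[C@H](C/C=C(\C)CO[Si](c2ccccc2)(c2ccccc2)C(C)(C)C)C1(C)C | intermediate
36 | bis-silyl ether of the target (1'-O-triethylsilyl; side-chain O-tert-butyldiphenylsilyl; 2R,2'S; all-E) | CC(C)=CC[C@@H](/C=C/C(C)=C/C=C/C(C)=C/C=C/C(C)=C/C=C/C=C(C)/C=C/C=C(C)/C=C/C1=C(C)CC[C@H](C/C=C(\C)CO[Si](c2ccccc2)(c2ccccc2)C(C)(C)C)C1(C)C)C(C)(C)O[Si](CC)(CC)CC | intermediate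
37 | (2R,2'S)-2-[(2E)-4-hydroxy-3-methylbut-2-en-1-yl]-2'-(3-methylbut-2-en-1-yl)-3',4'-didehydro-1',2'-dihydro-β,ψ-caroten-1'-ol (all-E) | CC(C)=CC[C@@H](/C=C/C(C)=C/C=C/C(C)=C/C=C/C(C)=C/C=C/C=C(C)/C=C/C=C(C)/C=C/C1=C(C)CC[C@H](C/C=C(\C)CO)C1(C)C)C(C)(C)O | target

**Count**
Total steps: 23. Longest linear sequence: 12 steps (steps 1–7, 9, 10, 13, 22, 23).

**Steps most likely to fail**

Step 22. The hydrozirconation may lose regiocontrol (zirconium left on C10'), excess Zr–H may add slowly to the polyene, and the alkenylzinc may be protonated or homocoupled before it couples. The fallback makes the C8'–C9' bond on a substrate without a polyene and closes the chain by olefination instead. It sets out from phosphonate 16 and iodide 33. One-pot hydrozirconation of 16 (Cp2Zr(H)Cl, THF, 50 °C), transmetalation with ZnCl2 and Pd(PPh3)4-catalysed coupling with 33 would give diethyl [(2E,4E,6E,8E,10S)-3,7,11-trimethyl-10-(3-methylbut-2-en-1-yl)-11-(triethylsilyloxy)dodeca-2,4,6,8-tetraen-1-yl]phosphonate F1. Its sodium anion and excess dialdehyde 17 would give, by Horner–Wadsworth–Emmons olefination, (2E,4E,6E,8E,10E,12E,14E,16E,18S)-2,7,11,15,19-pentamethyl-18-(3-methylbut-2-en-1-yl)-19-(triethylsilyloxy)icosa-2,4,6,8,10,12,14,16-octaenal F2. Wittig reaction of F2 with ylide 20 (from 14) would give the all-E product together with the 11Z isomer of 36 F3, and the iodine equilibration of step 13 would turn the mixture into 36, where the route is rejoined.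

Step 5. The amide base may also remove a γ-hydrogen of the enoate, which would give incomplete or unselective triflation. The fallback makes the enolate without any strong base. It sets out from enone 4. α-Iodination (I2, pyridine, CH2Cl2) would give ethyl (2E)-4-[(1S)-4-iodo-2,2-dimethyl-3-oxocyclohex-4-en-1-yl]-2-methylbut-2-enoate F4. Suzuki methylation (MeB(OH)2, PdCl2(dppf), K3PO4) would give ethyl (2E)-2-methyl-4-[(1R)-2,2,4-trimethyl-3-oxocyclohex-4-en-1-yl]but-2-enoate F5. Conjugate reduction of F5 with K[BH(s-Bu)3] would form enolate 7 directly, and PhNTf2 would trap it as triflate 8, where the route is rejoined.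

Step 15. Chemoselectivity between the two alkenes may erode, and the primary radical formed during borohydride demercuration may cyclise 5-exo onto the prenyl alkene. The fallback changes the hydration to a metal-hydride hydrogen-atom transfer on the unprotected alcohol. It sets out from (R)-lavandulol 23: Mukaiyama hydration (Co(acac)2 cat., PhSiH3, O2, i-PrOH/THF, rt) goes through the tertiary radical at C1', which has no fast cyclisation path, and prefers the less hindered 1,1-disubstituted alkene. It would give diol 27 directly, where the route is rejoined; no further compound arises (F0).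

**Further compounds**
F1 | step 22 | diethyl [(2E,4E,6E,8E,10S)-3,7,11-trimethyl-10-(3-methylbut-2-en-1-yl)-11-(triethylsilyloxy)dodeca-2,4,6,8-tetraen-1-yl]phosphonate | CC(C)=CC[C@@H](/C=C/C(C)=C/C=C/C(C)=C/CP(=O)(OCC)OCC)C(C)(C)O[Si](CC)(CC)CC
F2 | step 22 | (2E,4E,6E,8E,10E,12E,14E,16E,18S)-2,7,11,15,19-pentamethyl-18-(3-methylbut-2-en-1-yl)-19-(triethylsilyloxy)icosa-2,4,6,8,10,12,14,16-octaenal | CC(C)=CC[C@@H](/C=C/C(C)=C/C=C/C(C)=C/C=C/C(C)=C/C=C/C=C(C)/C=O)C(C)(C)O[Si](CC)(CC)CC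
F3 | step 22 | 11Z isomer of 36 | CC(C)=CC[C@@H](/C=C/C(C)=C/C=C/C(C)=C/C=C/C(C)=C/C=C/C=C(C)/C=C\C=C(C)\C=C\C1=C(C)CC[C@H](C/C=C(\C)CO[Si](c2ccccc2)(c2ccccc2)C(C)(C)C)C1(C)C)C(C)(C)O[Si](CC)(CC)CC
F4 | step 5 | ethyl (2E)-4-[(1S)-4-iodo-2,2-dimethyl-3-oxocyclohex-4-en-1-yl]-2-methylbut-2-enoate | O=C1C(I)=CC[C@H](C/C=C(\C)C(=O)OCC)C1(C)C
F5 | step 5 | ethyl (2E)-2-methyl-4-[(1R)-2,2,4-trimethyl-3-oxocyclohex-4-en-1-yl]but-2-enoate | O=C1C(C)=CC[C@H](C/C=C(\C)C(=O)OCC)C1(C)C
F0 | step 15 | none | none
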